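**Plan**
- Enabling feature: in the target, the methoxy oxygen of the 2-aryl ring, C2, C3 and the formyl carbon of the benzofuran correspond one-to-one to O1, C4, C3 and C2 of an isoflavone, and the furan oxygen is a 2'-oxygen of that isoflavone's ring B. The benzofuran is therefore a ring-switched, O-methylated 2'-hydroxyisoflavone.
- Retrosynthetic cuts, in order: the two O–benzyl bonds and the aryl O–CH3 bond; the furan O1–C2 bond (back to the pyranone of isoflavone 15); the pyranone O1–C2 bond and the C3–aryl bond (1,2-aryl shift back to chalcone 12); the enone Cα=Cβ bond (aldol); the side-chain C–OH and aryl–CH2 bonds of ring B (hydration, Claisen rearrangement).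
- Forward: ring B is prenylated by a Claisen rearrangement and hydrated (steps 1–7), then joined to ring A as a chalcone (step 8). The pyranone is the first ring to close (steps 9–10). In step 11 pyrrolidine opens it and the furan closes in its place. Methylation of the released phenol and hydrogenolysis finish the route (steps 12–13).
- Stereochemistry: the target has no stereocentre and no stereogenic double bond. The centres that arise in 8 and 13 are racemic and vanish in the same or the following step.

Key step: step 11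

Assumption: 1-[4-(benzyloxy)-2-hydroxyphenyl]ethan-1-one (11), the 4-O-benzyl ether of 2,4-dihydroxyacetophenone, is taken as a catalogue compound.

**Route**

Step 1
Reactants: 1 2,6-dihydroxy-4-methoxybenzaldehyde; 2 3-chloro-3-methylbut-1-yne
Product: 3 2-hydroxy-4-methoxy-6-[(2-methylbut-3-yn-2-yl)oxy]benzaldehyde
Conditions: K2CO3, KI, CuI (cat.), DMF, 60 °C
Reagents that add atoms: none
Why: Copper-assisted Williamson-type O-alkylation with the tertiary propargylic chloride; the two phenols of 1 are equivalent and the one left after the first alkylation is held in a hydrogen bond to the formyl group, so the mono-ether should dominate.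

Step 2
Reactants: 3 2-hydroxy-4-methoxy-6-[(2-methylbut-3-yn-2-yl)oxy]benzaldehyde
Product: 4 4-methoxy-2-(methoxymethoxy)-6-[(2-methylbut-3-yn-2-yl)oxy]benzaldehyde
Conditions: MOMCl, iPr2NEt, CH2Cl2, 0 → 40 °C
Reagents that add atoms: chloromethyl methyl ether, COCCl
Why: Williamson-type MOM protection of the remaining chelated phenol marks the oxygen that later becomes the furan oxygen with a group that can be removed without touching benzyl ethers.

Step 3
Reactants: 4 4-methoxy-2-(methoxymethoxy)-6-[(2-methylbut-3-yn-2-yl)oxy]benzaldehyde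
Product: 5 4-methoxy-2-(methoxymethoxy)-6-[(2-methylbut-3-en-2-yl)oxy]benzaldehyde
Conditions: H2 (1 atm), Lindlar cat., quinoline, EtOAc, rt
Reagents that add atoms: none
Why: Lindlar semi-hydrogenation should stop the terminal alkyne at the alkene and leave the aldehyde alone, giving the 1,1-dimethylallyl aryl ether needed for the sigmatropic step.

Step 4
Reactants: 5 4-methoxy-2-(methoxymethoxy)-6-[(2-methylbut-3-en-2-yl)oxy]benzaldehyde
Product: 6 2-hydroxy-4-methoxy-6-(methoxymethoxy)-3-(3-methylbut-2-en-1-yl)benzaldehyde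
Conditions: PhNEt2, 130 °C
Reagents that add atoms: none
Why: Aromatic Claisen rearrangement: the [3,3] shift delivers the allyl unit with inversion (1,1-dimethylallyl to prenyl) to the only hydrogen-bearing ortho carbon, the other ortho position carrying the formyl group, and tautomerisation returns the phenol.

Step 5
Reactants: 6 2-hydroxy-4-methoxy-6-(methoxymethoxy)-3-(3-methylbut-2-en-1-yl)benzaldehyde
Product: 7 2-(benzyloxy)-4-methoxy-6-(methoxymethoxy)-3-(3-methylbut-2-en-1-yl)benzaldehyde
Conditions: BnBr, K2CO3, DMF, 60 °C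
Reagents that add atoms: benzyl bromide, BrCc1ccccc1
Why: Williamson etherification of the hindered chelated phenoxide; the benzyl group keeps this oxygen out of the later ring switch and stops it cyclising onto the side chain.

Step 6
Reactants: 7 2-(benzyloxy)-4-methoxy-6-(methoxymethoxy)-3-(3-methylbut-2-en-1-yl)benzaldehyde
Product: 9 4-[2-(benzyloxy)-3-(hydroxymethyl)-6-methoxy-4-(methoxymethoxy)phenyl]-2-methylbutan-2-ol, via organomercury acetate 8 (not isolated)
Conditions: Hg(OAc)2, THF/H2O (1:1), rt; then 3 M NaOH, NaBH4, 0 °C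
Reagents that add atoms: water, O
Why: Oxymercuration–demercuration adds water in the Markovnikov sense to the trisubstituted alkene without cationic rearrangement, no phenol being free to close a chroman on the mercurinium ion; borohydride removes mercury and also reduces the aldehyde, which is accepted and corrected in step 7.

Step 7
Reactants: 9 4-[2-(benzyloxy)-3-(hydroxymethyl)-6-methoxy-4-(methoxymethoxy)phenyl]-2-methylbutan-2-ol
Product: 10 2-(benzyloxy)-3-(3-hydroxy-3-methylbutyl)-4-methoxy-6-(methoxymethoxy)benzaldehyde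
Conditions: MnO2, CH2Cl2, rt
Reagents that add atoms: none
Why: Manganese dioxide oxidation of the electron-rich benzylic alcohol should return the aldehyde, and the tertiary alcohol cannot be oxidised.

Step 8
Reactants: 10 2-(benzyloxy)-3-(3-hydroxy-3-methylbutyl)-4-methoxy-6-(methoxymethoxy)benzaldehyde; 11 1-[4-(benzyloxy)-2-hydroxyphenyl]ethan-1-one
Product: 12 (E)-1-[4-(benzyloxy)-2-hydroxyphenyl]-3-[2-(benzyloxy)-3-(3-hydroxy-3-methylbutyl)-4-methoxy-6-(methoxymethoxy)phenyl]prop-2-en-1-one
Conditions: KOH (50% aq.), EtOH/THF, rt → 40 °C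
Reagents that add atoms: none
Why: Claisen–Schmidt condensation of the acetophenone enolate with the non-enolisable aldehyde, E1cB dehydration giving the (E)-enone.

Step 9
Reactants: 12 (E)-1-[4-(benzyloxy)-2-hydroxyphenyl]-3-[2-(benzyloxy)-3-(3-hydroxy-3-methylbutyl)-4-methoxy-6-(methoxymethoxy)phenyl]prop-2-en-1-one
Product: 13 rac-1-[4-(benzyloxy)-2-hydroxyphenyl]-2-[2-(benzyloxy)-3-(3-hydroxy-3-methylbutyl)-4-methoxy-6-(methoxymethoxy)phenyl]-3,3-dimethoxypropan-1-one
Conditions: Tl(NO3)3·3H2O (1.1 equiv), MeOH/HC(OMe)3 (3:1), rt; NaHCO3 quench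
Reagents that add atoms: methanol, CO
Why: Thallium(III) nitrate oxidative rearrangement of a 2'-hydroxychalcone: oxythallation at Cα with methanol adding at Cβ, 1,2-shift of the electron-rich ring B as Tl(I) leaves and capture of the oxocarbenium ion by methanol; the new stereocentre is racemic and disappears in step 10.

Step 10
Reactants: 13 rac-1-[4-(benzyloxy)-2-hydroxyphenyl]-2-[2-(benzyloxy)-3-(3-hydroxy-3-methylbutyl)-4-methoxy-6-(methoxymethoxy)phenyl]-3,3-dimethoxypropan-1-one
Product: 15 7-(benzyloxy)-3-[2-(benzyloxy)-6-hydroxy-3-(3-hydroxy-3-methylbutyl)-4-methoxyphenyl]-4H-chromen-4-one, via MOM-protected isoflavone 14 (not isolated)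
Conditions: TsOH·H2O (10 mol%), MeOH, 40 °C; then HCl (to 1 M), 45 °C
Reagents that add atoms: none
Why: Acid-catalysed acetal ionisation lets the ring-A phenol, free from the start, close the pyranone (6-exo attack on the oxocarbenium ion, then loss of methanol) before the stronger acid of the second stage cleaves the aryl MOM ether, so the ring-B oxygen is unveiled only on a finished chromone; both events should be far faster than ionisation of the saturated tertiary alcohol, which has only ether neighbours.

Step 11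
Reactants: 15 7-(benzyloxy)-3-[2-(benzyloxy)-6-hydroxy-3-(3-hydroxy-3-methylbutyl)-4-methoxyphenyl]-4H-chromen-4-one
Product: 18 4-(benzyloxy)-2-[4-(benzyloxy)-2-hydroxyphenyl]-5-(3-hydroxy-3-methylbutyl)-6-methoxy-1-benzofuran-3-carbaldehyde, via ring-opened enaminone 16 (not isolated), via benzofuranyl iminium phenoxide 17 (not isolated)
Conditions: pyrrolidine (5 equiv), EtOH, 78 °C, N2; then aq. AcOH/NaOAc (pH 5), rt
Reagents that add atoms: none
Why: Proposed new method: pyrrolidine adds to C2 of the chromone and expels the ring-A phenoxide (O1–C2 cleavage) to give vinylogous amide 16, whose ketone is activated by a hydrogen bond from the phenol just released; the ring-B phenoxide adds to that ketone carbon and the enamine nitrogen pushes out hydroxide, giving the aromatic benzofuran as iminium 17, which the water set free hydrolyses to the aldehyde (completed in the pH 5 work-up). The closest known reaction types are the ring opening of chromones and isoflavones by secondary amines to enaminones and the acid cyclodehydration of α-formyl-2-hydroxydeoxybenzoin derivatives to 2-aryl-3-formylbenzofurans; the direct amine-mediated switch has not been shown. The furan closes by 5-exo-trig attack of the ring-B oxygen on the former C4 carbonyl (the new bond is O1–C2 of the benzofuran) followed by dehydration, and no stereocentre is formed. The step needs closure at the carbonyl carbon and not at the enamine carbon (which would end in a 3-aroylbenzofuran): in the neutral enaminone the latter is a 5-endo-trig conjugate addition that could go on only by losing amine, which excess pyrrolidine and the absence of acid disfavour, and reclosure of ring A to 15 is reversible under the same conditions. Only the ring-B oxygen flanked by hydrogen is free, the one next to the side chain being benzylated, so a single benzofuran regioisomer is possible. Aromatisation of the furan should make the exit irreversible, and any 16 left reverts to 15 on work-up and can be resubmitted.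

Step 12
Reactants: 18 4-(benzyloxy)-2-[4-(benzyloxy)-2-hydroxyphenyl]-5-(3-hydroxy-3-methylbutyl)-6-methoxy-1-benzofuran-3-carbaldehyde
Product: 19 4-(benzyloxy)-2-[4-(benzyloxy)-2-methoxyphenyl]-5-(3-hydroxy-3-methylbutyl)-6-methoxy-1-benzofuran-3-carbaldehyde
Conditions: MeI, K2CO3, DMF, rt
Reagents that add atoms: iodomethane, CI
Why: Williamson methylation of the only phenol (carbonate does not deprotonate the tertiary alcohol, and any lactol tautomer of 18 opens to the phenoxide under base) fixes the oxygen released in step 11 as the methoxy group of the target.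

Step 13
Reactants: 19 4-(benzyloxy)-2-[4-(benzyloxy)-2-methoxyphenyl]-5-(3-hydroxy-3-methylbutyl)-6-methoxy-1-benzofuran-3-carbaldehyde
Product: 20 Ebenfuran VI (4-hydroxy-2-(4-hydroxy-2-methoxyphenyl)-5-(3-hydroxy-3-methylbutyl)-6-methoxy-1-benzofuran-3-carbaldehyde)
Conditions: H2 (1 atm), 10% Pd/C, EtOAc, rt, stopped after 2 equiv H2
Reagents that add atoms: none
Why: Catalytic hydrogenolysis of the two aryl benzyl ethers; the aldehyde is a vinylogous formate conjugated through the furan oxygen, the furan double bond is aromatic and the tertiary alcohol is not benzylic, so all three should outlast O-benzyl cleavage.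

**Compound list**

1 | 2,6-dihydroxy-4-methoxybenzaldehyde | COc1cc(O)c(C=O)c(O)c1 | starting material
2 | 3-chloro-3-methylbut-1-yne | CC(C)(Cl)C#C | starting material
3 | 2-hydroxy-4-methoxy-6-[(2-methylbut-3-yn-2-yl)oxy]benzaldehyde | COc1cc(O)c(C=O)c(OC(C)(C)C#C)c1 | intermediate
4 | 4-methoxy-2-(methoxymethoxy)-6-[(2-methylbut-3-yn-2-yl)oxy]benzaldehyde | COCOc1cc(OC)cc(OC(C)(C)C#C)c1C=O | intermediate
5 | 4-methoxy-2-(methoxymethoxy)-6-[(2-methylbut-3-en-2-yl)oxy]benzaldehyde | COCOc1cc(OC)cc(OC(C)(C)C=C)c1C=O | intermediate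
6 | 2-hydroxy-4-methoxy-6-(methoxymethoxy)-3-(3-methylbut-2-en-1-yl)benzaldehyde | COCOc1cc(OC)c(CC=C(C)C)c(O)c1C=O | intermediate
7 | 2-(benzyloxy)-4-methoxy-6-(methoxymethoxy)-3-(3-methylbut-2-en-1-yl)benzaldehyde | COCOc1cc(OC)c(CC=C(C)C)c(OCc2ccccc2)c1C=O | intermediate
8 | rac-acetoxy{1-[2-(benzyloxy)-3-formyl-6-methoxy-4-(methoxymethoxy)phenyl]-3-hydroxy-3-methylbutan-2-yl}mercury (not isolated) | COCOc1cc(OC)c(CC([Hg]OC(C)=O)C(C)(C)O)c(OCc2ccccc2)c1C=O | intermediate
9 | 4-[2-(benzyloxy)-3-(hydroxymethyl)-6-methoxy-4-(methoxymethoxy)phenyl]-2-methylbutan-2-ol | COCOc1cc(OC)c(CCC(C)(C)O)c(OCc2ccccc2)c1CO | intermediate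
10 | 2-(benzyloxy)-3-(3-hydroxy-3-methylbutyl)-4-methoxy-6-(methoxymethoxy)benzaldehyde | COCOc1cc(OC)c(CCC(C)(C)O)c(OCc2ccccc2)c1C=O | intermediate
11 | 1-[4-(benzyloxy)-2-hydroxyphenyl]ethan-1-one | CC(=O)c1ccc(OCc2ccccc2)cc1O | starting material
12 | (E)-1-[4-(benzyloxy)-2-hydroxyphenyl]-3-[2-(benzyloxy)-3-(3-hydroxy-3-methylbutyl)-4-methoxy-6-(methoxymethoxy)phenyl]prop-2-en-1-one | COCOc1cc(OC)c(CCC(C)(C)O)c(OCc2ccccc2)c1/C=C/C(=O)c1ccc(OCc2ccccc2)cc1O | intermediate
13 | rac-1-[4-(benzyloxy)-2-hydroxyphenyl]-2-[2-(benzyloxy)-3-(3-hydroxy-3-methylbutyl)-4-methoxy-6-(methoxymethoxy)phenyl]-3,3-dimethoxypropan-1-one | COCOc1cc(OC)c(CCC(C)(C)O)c(OCc2ccccc2)c1C(C(OC)OC)C(=O)c1ccc(OCc2ccccc2)cc1O | intermediate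
14 | 7-(benzyloxy)-3-[2-(benzyloxy)-3-(3-hydroxy-3-methylbutyl)-4-methoxy-6-(methoxymethoxy)phenyl]-4H-chromen-4-one (not isolated) | O=c1c(-c2c(OCOC)cc(OC)c(CCC(C)(C)O)c2OCc2ccccc2)coc2cc(OCc3ccccc3)ccc12 | intermediate
15 | 7-(benzyloxy)-3-[2-(benzyloxy)-6-hydroxy-3-(3-hydroxy-3-methylbutyl)-4-methoxyphenyl]-4H-chromen-4-one | O=c1c(-c2c(O)cc(OC)c(CCC(C)(C)O)c2OCc2ccccc2)coc2cc(OCc3ccccc3)ccc12 | intermediate
16 | (E)-1-[4-(benzyloxy)-2-hydroxyphenyl]-2-[2-(benzyloxy)-6-hydroxy-3-(3-hydroxy-3-methylbutyl)-4-methoxyphenyl]-3-(pyrrolidin-1-yl)prop-2-en-1-one (not isolated) | O=C(c1ccc(OCc2ccccc2)cc1O)/C(=C/N1CCCC1)c1c(O)cc(OC)c(CCC(C)(C)O)c1OCc1ccccc1 | intermediate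
17 | 5-(benzyloxy)-2-[4-(benzyloxy)-5-(3-hydroxy-3-methylbutyl)-6-methoxy-3-(pyrrolidin-1-ium-1-ylidenemethyl)-1-benzofuran-2-yl]phenolate (not isolated) | [O-]c1cc(OCc2ccccc2)ccc1-c1oc2cc(OC)c(CCC(C)(C)O)c(OCc3ccccc3)c2c1C=[N+]1CCCC1 | intermediate
18 | 4-(benzyloxy)-2-[4-(benzyloxy)-2-hydroxyphenyl]-5-(3-hydroxy-3-methylbutyl)-6-methoxy-1-benzofuran-3-carbaldehyde | O=Cc1c(-c2ccc(OCc3ccccc3)cc2O)oc2cc(OC)c(CCC(C)(C)O)c(OCc3ccccc3)c12 | intermediate
19 | 4-(benzyloxy)-2-[4-(benzyloxy)-2-methoxyphenyl]-5-(3-hydroxy-3-methylbutyl)-6-methoxy-1-benzofuran-3-carbaldehyde | O=Cc1c(-c2ccc(OCc3ccccc3)cc2OC)oc2cc(OC)c(CCC(C)(C)O)c(OCc3ccccc3)c12 | intermediate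
20 | Ebenfuran VI, 4-hydroxy-2-(4-hydroxy-2-methoxyphenyl)-5-(3-hydroxy-3-methylbutyl)-6-methoxy-1-benzofuran-3-carbaldehyde | COc1cc(O)ccc1-c1oc2cc(OC)c(CCC(C)(C)O)c(O)c2c1C=O | target

**Totals**

Total step count: 13. Longest linear sequence: 13 steps (1 → 20; ketone 11 enters in step 8 as purchased).

**Steps most likely to fail**

1. Step 11 (carries the proposed method). The enaminone may return to the isoflavone on work-up without the furan having closed. The ring-B oxygen may instead close on the enamine carbon with loss of amine, giving an aroylbenzofuran. Hydroxide formed in the flask may also cut out the formyl carbon by retro-Claisen cleavage. The fallback uses known chemistry, sets out from 11 and 10 and rejoins the route at 19. The ring-A oxygen is methylated before the rings are joined, so no pyranone can form, and the ring switch is replaced by the established acid cyclisation of rearranged 2-hydroxychalcone acetals to 2-aryl-3-formylbenzofurans. O-Methylation of 11 (MeI, K2CO3, DMF) gives 1-[4-(benzyloxy)-2-methoxyphenyl]ethan-1-one F1. Claisen–Schmidt condensation with 10 gives (E)-1-[4-(benzyloxy)-2-methoxyphenyl]-3-[2-(benzyloxy)-3-(3-hydroxy-3-methylbutyl)-4-methoxy-6-(methoxymethoxy)phenyl]prop-2-en-1-one F2. The thallium(III) nitrate rearrangement of step 9 gives rac-1-[4-(benzyloxy)-2-methoxyphenyl]-2-[2-(benzyloxy)-3-(3-hydroxy-3-methylbutyl)-4-methoxy-6-(methoxymethoxy)phenyl]-3,3-dimethoxypropan-1-one F3. TsOH in MeOH removes the MOM group and the freed phenol closes on the acetal carbon to the cyclic acetal [4-(benzyloxy)-5-(3-hydroxy-3-methylbutyl)-2,6-dimethoxy-2,3-dihydro-1-benzofuran-3-yl][4-(benzyloxy)-2-methoxyphenyl]methanone F4. Catalytic p-TsOH in (CF3)2CHOH at low temperature then reopens F4 and recloses the phenol on the ketone with loss of water and methanol, which should give 19 directly.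

2. Step 9. Thallium(III) may oxidise the electron-rich ring B or the free ring-A phenol instead of oxythallating the enone. The ring-A phenol may also capture the thallated intermediate (aurone-type closure) before the aryl group shifts. The fallback sets out from 12 and returns to the route at 15. It replaces the oxidative aryl shift by a non-oxidative 1,2-acyl shift of the chalcone epoxide, which gives the same carbon skeleton. MOM protection of the ring-A phenol of 12 (MOMCl, K2CO3, acetone) gives (E)-1-[4-(benzyloxy)-2-(methoxymethoxy)phenyl]-3-[2-(benzyloxy)-3-(3-hydroxy-3-methylbutyl)-4-methoxy-6-(methoxymethoxy)phenyl]prop-2-en-1-one F5. Weitz–Scheffer epoxidation (H2O2, NaOH, MeOH/THF) gives rac-trans-[4-(benzyloxy)-2-(methoxymethoxy)phenyl]{3-[2-(benzyloxy)-3-(3-hydroxy-3-methylbutyl)-4-methoxy-6-(methoxymethoxy)phenyl]oxiran-2-yl}methanone F6. BF3·OEt2 (CH2Cl2, −20 °C) opens the epoxide at the benzylic carbon and the aroyl group migrates (Meinwald-type rearrangement) to rac-3-[4-(benzyloxy)-2-(methoxymethoxy)phenyl]-2-[2-(benzyloxy)-3-(3-hydroxy-3-methylbutyl)-4-methoxy-6-(methoxymethoxy)phenyl]-3-oxopropanal F7. Dilute methanolic HCl cleaves both MOM ethers, the ortho-acyl one expected first, and the ring-A phenol condenses with the formyl group to give 15.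

3. Step 10. The MOM ether may be lost before the pyranone has closed, so that the ring-B oxygen takes the acetal carbon in a faster five-ring closure. The acid may also ionise the tertiary alcohol. The fallback sets out from 12 and returns to the route at 15. It makes the pyranone O–C bond before the aryl shift. Base-induced oxa-Michael closure of 12 (NaOAc, EtOH, reflux) gives the flavanone rac-7-(benzyloxy)-2-[2-(benzyloxy)-3-(3-hydroxy-3-methylbutyl)-4-methoxy-6-(methoxymethoxy)phenyl]-2,3-dihydro-4H-chromen-4-one F8. Oxidative 2,3-aryl migration with PhI(OH)OTs in MeCN (iodination of the enol at C3, shift of the electron-rich aryl group from C2, loss of a proton) gives MOM-protected isoflavone 14, now isolated. Its MOM ether is then cleaved (HCl, MeOH, 45 °C) on a finished chromone, where no other ring closure is open, to give 15.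

**Further compounds**

F1 | step 11 | 1-[4-(benzyloxy)-2-methoxyphenyl]ethan-1-one | CC(=O)c1ccc(OCc2ccccc2)cc1OC
F2 | step 11 | (E)-1-[4-(benzyloxy)-2-methoxyphenyl]-3-[2-(benzyloxy)-3-(3-hydroxy-3-methylbutyl)-4-methoxy-6-(methoxymethoxy)phenyl]prop-2-en-1-one | COCOc1cc(OC)c(CCC(C)(C)O)c(OCc2ccccc2)c1/C=C/C(=O)c1ccc(OCc2ccccc2)cc1OC
F3 | step 11 | rac-1-[4-(benzyloxy)-2-methoxyphenyl]-2-[2-(benzyloxy)-3-(3-hydroxy-3-methylbutyl)-4-methoxy-6-(methoxymethoxy)phenyl]-3,3-dimethoxypropan-1-one | COCOc1cc(OC)c(CCC(C)(C)O)c(OCc2ccccc2)c1C(C(OC)OC)C(=O)c1ccc(OCc2ccccc2)cc1OC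
F4 | step 11 | [4-(benzyloxy)-5-(3-hydroxy-3-methylbutyl)-2,6-dimethoxy-2,3-dihydro-1-benzofuran-3-yl][4-(benzyloxy)-2-methoxyphenyl]methanone (racemic, cis/trans mixture) | COC1Oc2cc(OC)c(CCC(C)(C)O)c(OCc3ccccc3)c2C1C(=O)c1ccc(OCc2ccccc2)cc1OC
F5 | step 9 | (E)-1-[4-(benzyloxy)-2-(methoxymethoxy)phenyl]-3-[2-(benzyloxy)-3-(3-hydroxy-3-methylbutyl)-4-methoxy-6-(methoxymethoxy)phenyl]prop-2-en-1-one | COCOc1cc(OC)c(CCC(C)(C)O)c(OCc2ccccc2)c1/C=C/C(=O)c1ccc(OCc2ccccc2)cc1OCOC
F6 | step 9 | rac-trans-[4-(benzyloxy)-2-(methoxymethoxy)phenyl]{3-[2-(benzyloxy)-3-(3-hydroxy-3-methylbutyl)-4-methoxy-6-(methoxymethoxy)phenyl]oxiran-2-yl}methanone (one enantiomer drawn) | O=C(c1ccc(OCc2ccccc2)cc1OCOC)[C@@H]1O[C@H]1c1c(OCOC)cc(OC)c(CCC(C)(C)O)c1OCc1ccccc1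
F7 | step 9 | rac-3-[4-(benzyloxy)-2-(methoxymethoxy)phenyl]-2-[2-(benzyloxy)-3-(3-hydroxy-3-methylbutyl)-4-methoxy-6-(methoxymethoxy)phenyl]-3-oxopropanal | O=CC(C(=O)c1ccc(OCc2ccccc2)cc1OCOC)c1c(OCOC)cc(OC)c(CCC(C)(C)O)c1OCc1ccccc1
F8 | step 10 | rac-7-(benzyloxy)-2-[2-(benzyloxy)-3-(3-hydroxy-3-methylbutyl)-4-methoxy-6-(methoxymethoxy)phenyl]-2,3-dihydro-4H-chromen-4-one | O=C1CC(c2c(OCOC)cc(OC)c(CCC(C)(C)O)c2OCc2ccccc2)Oc2cc(OCc3ccccc3)ccc12
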